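(The earlier runs and the new flask stem from a simulated flask for an exercise, and the scatter is random.)

The winter run ended higher than the summer run, at 44.8% against 12.5%, but it was warmer and held more capture agent. Maple repeats winter's temperature with less capture agent, so I asked what would have to be true for maple to end below winter.

common to all: substrate 1.4 M; gas 180 mM (held)

| flask | first nucleophile | capture agent | temperature | remark | time |
|---|---|---|---|---|---|
| summer | 0.98 M | 0.019 M | −5 °C | run made earlier |  |
| winter | 0.98 M | 0.042 M | 20 °C | run made earlier |  |
| alder | 0.980 M | 0.0280 M | 0 °C |  | 40 min |
| ash | 0.980 M | 0.0280 M | 40 °C |  | 40 min |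
| maple | 0.980 M | 0.0280 M | 20 °C |  | 40 min |

- summer (time / min: target / %): 3.00: 1.8; 5.00: 2.2; 8.00: 4.1; 15.0: 7.0; 25.0: 9.0; 40.0: 12.5
- winter (time / min: target / %): 1.00: 14.0; 3.00: 29.8; 6.00: 39.7; 8.00: 42.3; 12.0: 43.9; 15.0: 44.8

(readings scatter by 0.3 percentage points)

* the flask that comes out highest in amount of target, in percent of the substrate charged, or "all alike" when all lie within 1.5 percentage points (alder / ash / maple / all alike)
* target at the end, in percent of the substrate charged, alder
* target at the end, in percent of the substrate charged, ash
* target at the end, in percent of the substrate charged, maple

Winter's last reading meant 0.627 M of target on 0.042 M of capture agent, or 14.9 turnovers. If capture agent stops after that count, maple stops at 29.9%. The other reading is that winter's substrate was consumed and its plateau is a share, which capture agent does not enter. First nucleophile had not stopped winter, since 0.353 M of it remained by this count. The runs moved temperature and capture agent together, so they could not separate these readings. I took the share, the simpler one, and it puts maple 15 percentage points above the turnover cap.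

For the share I defined the break-even concentration, the [first nucleophile] at which target and everything else form equally fast, a selectivity factor written as a concentration. Held constant, it gives this balance: substrate consumed equals target formed plus the break-even concentration times ln([first nucleophile] at start over [first nucleophile] at end). Winter gives 0.756 M. Maple matches winter in temperature, substrate, first nucleophile and gas, but holds 0.0280 M of capture agent against winter's 0.042 M; because I had assumed that capture agent does not enter the share, I expected maple to return about 44.8%.

The forecast read the winter curve as “a catalyst-like capture agent” and gave 22.3% for alder, 35% for ash and 30% for maple, with ash highest. My maple stood above even the forecast's high end for ash, 42%, so I expected maple highest.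

Maple gave 45.0%, against 36.7% for ash and 23.2% for alder, so maple was highest, and the forecast's maple was 15 points short. At 40.0 min, maple held 0% of its substrate and >99.9% of its capture agent. Maple's own figure in the balance gives a break-even concentration of 0.748 M.

    substrate → open intermediate (k = 3.20 × 10⁻⁴ s⁻¹, Ea = 89.0 kJ mol⁻¹)
    first nucleophile + open intermediate → target (k = 0.210 M⁻¹ s⁻¹, Ea = 46.0 kJ mol⁻¹)
    second nucleophile + open intermediate → other capture product (k = 2.40 M⁻¹ s⁻¹, Ea = 38.0 kJ mol⁻¹)
    open intermediate → solvolysis product (k = 0.0600 s⁻¹, Ea = 71.0 kJ mol⁻¹)
    substrate + open intermediate → side product (k = 1.50 × 10⁻⁴ M⁻¹ s⁻¹, Ea = 77.0 kJ mol⁻¹)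
    open intermediate + capture agent → trapped intermediate (k = 3.80 × 10⁻⁵ M⁻¹ s⁻¹, Ea = 60.0 kJ mol⁻¹)
    gas ⇌ second nucleophile, rate k7*(csat - [second nucleophile]) (kL = 0.00160 s⁻¹)
    (constants at 0 °C)

I then took maple with 2.5 M of first nucleophile. Starting from a guess of 0.980 M of target, the balance with winter's break-even concentration returned 1.02 M, then 1.00 M, or 71.5% of the substrate. The computed flask gave 70.5%.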